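## Retrosynthetic overview
1. Maackiaflavanone A comes from a (2S)-flavanone carrying 5-OAc and 2'-OMOM. The (2S) enantiomer is taken from the racemate by a Noyori-type transfer-hydrogenation kinetic resolution.
2. The 8-prenyl/5-OH pair comes from a 5-O-prenyl ether by a Claisen–Cope sequence. It is run after ring C is closed, so 6- and 8-substitution cannot be confused.
3. Ring C comes from oxa-Michael closure of a 2'-hydroxychalcone. The chalcone comes from a Claisen–Schmidt aldol condensation (key C–C bond) of a ring A acetophenone with a ring B/D chromene aldehyde.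
4. The acetophenone comes from phloroacetophenone (4-O-methylation, mono-O-prenylation). The aldehyde comes from resorcinol and senecioic acid (chromanone, chromene, ortho-formylation, MOM).
5. Ring order: ring D (dimethylpyran) first, ring C (pyranone) last. Rings A and B are bought.

Assumption: the stereocentre in the SMILES is read as (2S). Racemic compounds are written without stereo marks.

## Route

Step 1
Reactants: 1 resorcinol; 2 3-methylbut-2-enoic acid (senecioic acid)
Product: 4 7-hydroxy-2,2-dimethylchroman-4-one, via aryl enone 3 (not isolated)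
Conditions: P2O5, MeSO3H, 70 °C, 45 min; ice water
Reagents that add atoms: none
Why: Friedel–Crafts acylation of resorcinol at C-4 (para to one OH, ortho to the other) gives enone 3, whose ortho-OH adds to the β,β-dimethyl enone in an acid-promoted intramolecular oxa-Michael reaction to close ring D; no stereocentre is formed.

Step 2
Reactants: 4 7-hydroxy-2,2-dimethylchroman-4-one
Product: 5 7-(tert-butyldimethylsilyloxy)-2,2-dimethylchroman-4-one
Conditions: TBSCl, imidazole, DMF, rt
Reagents that add atoms: tert-butyldimethylsilyl chloride, CC(C)(C)[Si](C)(C)Cl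
Why: Imidazole-promoted silylation masks the phenol, so the ketone is not deactivated as a vinylogous phenoxide in step 3 and the later 4-chromanol cannot collapse to a para-quinone methide.

Step 3
Reactants: 5 7-(tert-butyldimethylsilyloxy)-2,2-dimethylchroman-4-one
Product: 6 (±)-7-(tert-butyldimethylsilyloxy)-2,2-dimethylchroman-4-ol
Conditions: NaBH4, THF/MeOH, 0 °C to rt
Reagents that add atoms: none
Why: Borohydride 1,2-reduction of the aryl ketone leaves the aryl silyl ether alone; the C-4 carbinol centre forms as a racemate and is erased in step 4.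

Step 4
Reactants: 6 (±)-7-(tert-butyldimethylsilyloxy)-2,2-dimethylchroman-4-ol
Product: 7 7-(tert-butyldimethylsilyloxy)-2,2-dimethyl-2H-chromene
Conditions: p-TsOH·H2O (3 mol %), toluene, 4 Å MS, 80 °C, 1 h
Reagents that add atoms: none
Why: Acid-catalysed E1 dehydration runs through a benzylic cation stabilised by the ring oxygen and the 7-silyloxy group, under catalytic acid that aryl TBS ethers tolerate, and gives the conjugated 2H-chromene.

Step 5
Reactants: 7 7-(tert-butyldimethylsilyloxy)-2,2-dimethyl-2H-chromene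
Product: 8 2,2-dimethyl-2H-chromen-7-ol
Conditions: Bu4NF, AcOH (1:1), THF, 0 °C
Reagents that add atoms: none
Why: Fluoride-induced desilylation is driven by the strong Si–F bond, and the acetic acid buffer keeps the medium neutral so the chromene is untouched.

Step 6
Reactants: 8 2,2-dimethyl-2H-chromen-7-ol
Product: 10 7-hydroxy-2,2-dimethyl-2H-chromene-6-carbaldehyde, via hydroxymethylphenol 9 (not isolated)
Conditions: MgCl2, Et3N, (CH2O)n, MeCN, reflux, 3 h; 1 M HCl
Reagents that add atoms: paraformaldehyde (reacts as formaldehyde), C=O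
Why: In this Casnati–Skattebøl ortho-formylation the magnesium phenoxide delivers formaldehyde only ortho to the OH, at the open C-6 (also para to the ring oxygen) rather than at C-8 squeezed between two oxygens, and a second formaldehyde oxidises benzylic alcohol 9 by hydride transfer.

Step 7
Reactants: 10 7-hydroxy-2,2-dimethyl-2H-chromene-6-carbaldehyde
Product: 11 7-(methoxymethoxy)-2,2-dimethyl-2H-chromene-6-carbaldehyde
Conditions: MOMCl, i-Pr2NEt, CH2Cl2, 0 °C to rt
Reagents that add atoms: chloromethyl methyl ether, COCCl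
Why: O-alkylation to the MOM acetal gives a non-enolisable aldehyde with no acidic proton that survives the strong base of step 10.

Step 8
Reactants: 12 2,4,6-trihydroxyacetophenone (phloroacetophenone)
Product: 13 2,6-dihydroxy-4-methoxyacetophenone
Conditions: Me2SO4 (1.0 equiv), K2CO3, acetone, reflux
Reagents that add atoms: dimethyl sulfate, COS(=O)(=O)OC
Why: This Williamson O-methylation is selective because the 4-OH is the most acidic and is not held in the hydrogen bond to the acetyl group, so one equivalent of Me2SO4 stops at the 4-methyl ether.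

Step 9
Reactants: 13 2,6-dihydroxy-4-methoxyacetophenone; 14 prenyl bromide (1-bromo-3-methylbut-2-ene)
Product: 15 1-[2-hydroxy-4-methoxy-6-(3-methylbut-2-enyloxy)phenyl]ethanone
Conditions: K2CO3, acetone, reflux
Reagents that add atoms: none
Why: Williamson O-alkylation in a weak-base aprotic medium favours O- over C-attack; the two OH groups of 13 are equivalent and the remaining one is firmly chelated after the first alkylation, so the reaction stops at the mono-ether, which serves as protecting group for the future 5-OH and as latent 8-prenyl group.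

Step 10
Reactants: 15 1-[2-hydroxy-4-methoxy-6-(3-methylbut-2-enyloxy)phenyl]ethanone; 11 7-(methoxymethoxy)-2,2-dimethyl-2H-chromene-6-carbaldehyde
Product: 17 (E)-1-[2-hydroxy-4-methoxy-6-(3-methylbut-2-enyloxy)phenyl]-3-[7-(methoxymethoxy)-2,2-dimethyl-2H-chromen-6-yl]prop-2-en-1-one, via aldol adduct 16 (not isolated)
Conditions: KOH, EtOH/H2O, 0 °C to rt, 48 h; cold dilute HCl to pH 6
Reagents that add atoms: none
Why: In this Claisen–Schmidt (crossed aldol) condensation only 15 can form an enolate and only 11 is an aldehyde, aldol 16 loses water by E1cB to the conjugated (E)-enone, and MOM ether, prenyl ether and chromene are all base-stable.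

Step 11
Reactants: 17 the (E)-chalcone
Product: 18 (±)-7-methoxy-2-[7-(methoxymethoxy)-2,2-dimethyl-2H-chromen-6-yl]-5-(3-methylbut-2-enyloxy)chroman-4-one
Conditions: NaOAc, EtOH, reflux, 24–48 h
Reagents that add atoms: none
Why: Base-mediated intramolecular oxa-Michael addition (6-endo-trig) of the only free phenol is driven by relief of the twist in the 2',6'-disubstituted chalcone; C-2 is created here as a racemate and is resolved in step 14.

Step 12
Reactants: 18 the (±)-5-O-prenyl flavanone
Product: 21 (±)-5-hydroxy-7-methoxy-2-[7-(methoxymethoxy)-2,2-dimethyl-2H-chromen-6-yl]-8-(3-methylbut-2-enyl)chroman-4-one, via ortho-dienone 19 (not isolated), via para-dienone 20 (not isolated)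
Conditions: Eu(fod)3 (10 mol %), NaHCO3, PhCl, 85 °C, 24 h (fod = 6,6,7,7,8,8,8-heptafluoro-2,2-dimethyloctane-3,5-dionate)
Reagents that add atoms: none
Why: A Lewis-acid-catalysed aromatic Claisen rearrangement (O-5 to C-6, reverse prenyl) is followed by a Cope rearrangement (C-6 to C-8, normal prenyl) and enolisation, with europium chelating the C-4 carbonyl and O-5; because ring C is closed the para position can only be C-8, and C-2 is still racemic so no stereochemical information can be lost.

Step 13
Reactants: 21 the (±)-5-hydroxy-8-prenyl flavanone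
Product: 22 (±)-5-acetoxy-7-methoxy-2-[7-(methoxymethoxy)-2,2-dimethyl-2H-chromen-6-yl]-8-(3-methylbut-2-enyl)chroman-4-one
Conditions: Ac2O, pyridine, DMAP (cat.), CH2Cl2, rt
Reagents that add atoms: acetic anhydride, CC(=O)OC(C)=O
Why: DMAP-catalysed acylation of the chelated 5-OH breaks the hydrogen bond, makes the ketone more electrophilic and removes an O,O-chelating site that could bind ruthenium in step 14.

Step 14
Reactants: 22 the (±)-5-acetoxy flavanone
Product: 23 (2S)-5-acetoxy-7-methoxy-2-[7-(methoxymethoxy)-2,2-dimethyl-2H-chromen-6-yl]-8-(3-methylbut-2-enyl)chroman-4-one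
Conditions: RuCl(p-cymene)[(R,R)-TsDPEN] (1–2 mol %), HCO2H/Et3N (5:2), EtOAc, rt, stopped at 52–55 % conversion (chiral HPLC); SiO2 separation
Reagents that add atoms: none
Why: Noyori–Ikariya asymmetric transfer hydrogenation serves as a kinetic resolution: the (R,R)-catalyst makes a (4R)-carbinol, which corresponds to the easy attack leading to the 2,4-cis flavan-4-ol only for the (2R)-ketone, so that enantiomer is consumed and the mismatched (2S)-ketone 23 is recovered in high ee (at most half of the material), while C=C bonds, acetate and MOM are untouched.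

Step 15
Reactants: 23 the (2S)-5-acetoxy flavanone
Product: 25 maackiaflavanone A [(2S)-5-hydroxy-2-(7-hydroxy-2,2-dimethyl-2H-chromen-6-yl)-7-methoxy-8-(3-methylbut-2-enyl)chroman-4-one], via (S)-5-hydroxy MOM ether 24 (not isolated)
Conditions: HCl (cat., ca. 0.5 M), MeOH, 0 °C to rt; pH 7 phosphate buffer
Reagents that add atoms: none
Why: Acid-catalysed transesterification of the activated aryl acetate and acetal exchange of the MOM ether with methanol free both phenols; the 8-prenyl group has no free ortho-OH to cyclise onto, and mild acid at or below rt avoids the base-induced retro-oxa-Michael path that racemises flavanones, so (2S) is kept.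

## Compound list
1 | resorcinol | Oc1cccc(O)c1 | starting material
2 | 3-methylbut-2-enoic acid | CC(C)=CC(=O)O | starting material
3 | 1-(2,4-dihydroxyphenyl)-3-methylbut-2-en-1-one (not isolated) | CC(C)=CC(=O)c1ccc(O)cc1O | intermediate
4 | 7-hydroxy-2,2-dimethylchroman-4-one | CC1(C)CC(=O)c2ccc(O)cc2O1 | intermediate
5 | 7-(tert-butyldimethylsilyloxy)-2,2-dimethylchroman-4-one | CC1(C)CC(=O)c2ccc(O[Si](C)(C)C(C)(C)C)cc2O1 | intermediate
6 | (±)-7-(tert-butyldimethylsilyloxy)-2,2-dimethylchroman-4-ol | CC1(C)CC(O)c2ccc(O[Si](C)(C)C(C)(C)C)cc2O1 | intermediate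
7 | 7-(tert-butyldimethylsilyloxy)-2,2-dimethyl-2H-chromene | CC1(C)C=Cc2ccc(O[Si](C)(C)C(C)(C)C)cc2O1 | intermediate
8 | 2,2-dimethyl-2H-chromen-7-ol | CC1(C)C=Cc2ccc(O)cc2O1 | intermediate
9 | 6-(hydroxymethyl)-2,2-dimethyl-2H-chromen-7-ol (present as magnesium phenoxide; not isolated) | CC1(C)C=Cc2cc(CO)c(O)cc2O1 | intermediate
10 | 7-hydroxy-2,2-dimethyl-2H-chromene-6-carbaldehyde | CC1(C)C=Cc2cc(C=O)c(O)cc2O1 | intermediate
11 | 7-(methoxymethoxy)-2,2-dimethyl-2H-chromene-6-carbaldehyde | CC1(C)C=Cc2cc(C=O)c(OCOC)cc2O1 | intermediate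
12 | 2,4,6-trihydroxyacetophenone | CC(=O)c1c(O)cc(O)cc1O | starting material
13 | 2,6-dihydroxy-4-methoxyacetophenone | CC(=O)c1c(O)cc(OC)cc1O | intermediate
14 | prenyl bromide | CC(C)=CCBr | starting material
15 | 1-[2-hydroxy-4-methoxy-6-(3-methylbut-2-enyloxy)phenyl]ethanone | CC(=O)c1c(O)cc(OC)cc1OCC=C(C)C | intermediate
16 | (±)-aldol adduct, 3-hydroxy-1-[2-hydroxy-4-methoxy-6-(3-methylbut-2-enyloxy)phenyl]-3-[7-(methoxymethoxy)-2,2-dimethyl-2H-chromen-6-yl]propan-1-one (not isolated) | COc1cc(O)c(C(=O)CC(O)c2cc3c(cc2OCOC)OC(C)(C)C=C3)c(OCC=C(C)C)c1 | intermediate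
17 | (E)-chalcone | COc1cc(O)c(C(=O)/C=C/c2cc3c(cc2OCOC)OC(C)(C)C=C3)c(OCC=C(C)C)c1 | intermediate
18 | (±)-5-O-prenyl-7-methoxy flavanone with 2'-OMOM | COc1cc(OCC=C(C)C)c2c(c1)OC(c1cc3c(cc1OCOC)OC(C)(C)C=C3)CC2=O | intermediate
19 | ortho-dienone carrying 6-(1,1-dimethylallyl), diastereomer mixture (not isolated) | COC1=CC2=C(C(=O)CC(c3cc4c(cc3OCOC)OC(C)(C)C=C4)O2)C(=O)C1C(C)(C)C=C | intermediate
20 | para-dienone carrying 8-prenyl, diastereomer mixture (not isolated) | COC1=CC(=O)C2=C(OC(c3cc4c(cc3OCOC)OC(C)(C)C=C4)CC2=O)C1CC=C(C)C | intermediate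
21 | (±)-5-hydroxy-7-methoxy-8-prenyl flavanone with 2'-OMOM | COc1cc(O)c2c(c1CC=C(C)C)OC(c1cc3c(cc1OCOC)OC(C)(C)C=C3)CC2=O | intermediate
22 | (±)-5-acetoxy-7-methoxy-8-prenyl flavanone with 2'-OMOM | COc1cc(OC(C)=O)c2c(c1CC=C(C)C)OC(c1cc3c(cc1OCOC)OC(C)(C)C=C3)CC2=O | intermediate
23 | (2S)-5-acetoxy-7-methoxy-8-prenyl flavanone with 2'-OMOM | COc1cc(OC(C)=O)c2c(c1CC=C(C)C)O[C@H](c1cc3c(cc1OCOC)OC(C)(C)C=C3)CC2=O | intermediate
24 | (2S)-5-hydroxy-7-methoxy-8-prenyl flavanone with 2'-OMOM (not isolated) | COc1cc(O)c2c(c1CC=C(C)C)O[C@H](c1cc3c(cc1OCOC)OC(C)(C)C=C3)CC2=O | intermediate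
25 | maackiaflavanone A, (2S) | COc1cc(O)c2c(c1CC=C(C)C)O[C@H](c1cc3c(cc1O)OC(C)(C)C=C3)CC2=O | target

## Totals and risks
Total step count: 15.
Longest linear sequence: 13 (steps 1–7, then 10–15). Steps 8–9 form the short branch.

**Step 14 (kinetic resolution).** The very electron-rich ketone with a peri-acetoxy group may be reduced too slowly or with too small a selectivity factor.

The fallback is a classical resolution through covalent diastereomers. It sets out from 21 and comes back at 24. Compound 21 is acylated on the 5-OH with (1S)-(−)-camphanic chloride (Et3N, DMAP, CH2Cl2). The two diastereomeric esters are separated by chromatography and crystallisation. The one kept is (2S)-5-O-[(1S,4R)-camphanoyl] flavanone F6. Its configuration is checked by CD, with a positive band near 330 nm and a negative band near 290 nm for (2S). Sc(OTf)3-catalysed methanolysis of this chelation-activated aryl ester (MeOH, 40 °C) then gives 24, here isolated. Compound 24 goes on under the conditions of step 15.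

**Step 12 (Claisen–Cope).** The sequence can stop at the 6-(1,1-dimethylallyl) isomer or lose the prenyl group.

The fallback places the prenyl group on carbon before the aldol step. It sets out from 13 and comes back at 24.
- Symmetrical 13 is C-prenylated with 14 in aqueous KOH at 0 °C, so only one mono-C-prenyl product is possible. This gives 2,6-dihydroxy-4-methoxy-3-prenylacetophenone F1.
- One equivalent of MOMCl with i-Pr2NEt reacts at the less hindered OH, remote from the prenyl group, to give 2-hydroxy-4-methoxy-6-(methoxymethoxy)-3-prenylacetophenone F2.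
- Claisen–Schmidt condensation of F2 with 11 (KOH, EtOH) gives the 3'-prenyl chalcone F3.
- NaOAc in refluxing EtOH closes ring C through the only free OH, the one next to the prenyl group, to give the (±)-5,2'-bis-MOM 8-prenyl flavanone F4.
- The transfer-hydrogenation resolution of step 14 leaves the (2S)-5,2'-bis-MOM 8-prenyl flavanone F5.
- Under the conditions of step 15 the chelation-activated 5-O-MOM group falls first, giving 24 and then 25.

**Step 15 (final unmasking).** Protic acid can reversibly open ring C, because the benzylic C-2 sits on a 2',4'-dioxygenated ring B. This would erode the ee.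

The fallback changes the protecting groups before the resolution, so the enantioenriched flavanone never meets protic mineral acid. It sets out from 21 and comes back at 25. Compound 21 is freed with HCl/MeOH while still racemic, giving (±)-maackiaflavanone A F7. TBSOTf with 2,6-lutidine (CH2Cl2, 0 °C) gives the (±)-5,2'-bis-TBS ether F8. Resolution with the same (R,R)-catalyst leaves the (2S)-5,2'-bis-TBS ether F9. Et3N·3HF in THF at rt then gives 25.

## Further compounds
F1 | step 12 | 1-[2,6-dihydroxy-4-methoxy-3-(3-methylbut-2-enyl)phenyl]ethanone | CC(=O)c1c(O)cc(OC)c(CC=C(C)C)c1O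
F2 | step 12 | 1-[2-hydroxy-4-methoxy-6-(methoxymethoxy)-3-(3-methylbut-2-enyl)phenyl]ethanone | CC(=O)c1c(OCOC)cc(OC)c(CC=C(C)C)c1O
F3 | step 12 | (E)-2'-hydroxy-4'-methoxy-6'-(methoxymethoxy)-3'-prenyl chalcone with the MOM-protected chromenyl ring B | COCOc1cc(OC)c(CC=C(C)C)c(O)c1C(=O)/C=C/c1cc2c(cc1OCOC)OC(C)(C)C=C2
F4 | step 12 | (±)-7-methoxy-5-(methoxymethoxy)-2-[7-(methoxymethoxy)-2,2-dimethyl-2H-chromen-6-yl]-8-(3-methylbut-2-enyl)chroman-4-one | COc1cc(OCOC)c2c(c1CC=C(C)C)OC(c1cc3c(cc1OCOC)OC(C)(C)C=C3)CC2=O
F5 | step 12 | (2S)-7-methoxy-5-(methoxymethoxy)-2-[7-(methoxymethoxy)-2,2-dimethyl-2H-chromen-6-yl]-8-(3-methylbut-2-enyl)chroman-4-one | COc1cc(OCOC)c2c(c1CC=C(C)C)O[C@H](c1cc3c(cc1OCOC)OC(C)(C)C=C3)CC2=O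
F6 | step 14 | (2S)-flavanone 5-O-(1S,4R)-camphanate with 2'-OMOM | COc1cc(OC(=O)[C@@]23CC[C@@](C)(C(=O)O2)C3(C)C)c2c(c1CC=C(C)C)O[C@H](c1cc3c(cc1OCOC)OC(C)(C)C=C3)CC2=O
F7 | step 15 | (±)-maackiaflavanone A | COc1cc(O)c2c(c1CC=C(C)C)OC(c1cc3c(cc1O)OC(C)(C)C=C3)CC2=O
F8 | step 15 | (±)-5,2'-bis(tert-butyldimethylsilyl) ether of maackiaflavanone A | COc1cc(O[Si](C)(C)C(C)(C)C)c2c(c1CC=C(C)C)OC(c1cc3c(cc1O[Si](C)(C)C(C)(C)C)OC(C)(C)C=C3)CC2=O
F9 | step 15 | (2S)-5,2'-bis(tert-butyldimethylsilyl) ether of maackiaflavanone A | COc1cc(O[Si](C)(C)C(C)(C)C)c2c(c1CC=C(C)C)O[C@H](c1cc3c(cc1O[Si](C)(C)C(C)(C)C)OC(C)(C)C=C3)CC2=O
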